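Ring B (C5–C10) is treated as a [4+2] retron. It is cut across C5–C6 and C7–C8 into a diene C8=C9–C10=C5 carried on ring A and methyl vinyl ketone (C6=C7). One catalytic asymmetric Diels–Alder reaction closes ring B, sets the quaternary C5 (bearing C14) in the absolute sense, and puts an acetyl group on C7 beside an oxygen on C8. These become the isopropenyl group and the C8 ketone, and the surviving C9=C10 alkene later gives the trans ring fusion and the C9 oxygen. The diene partner is an achiral silyl trienol ether whose exocyclic C4 methylene cannot turn s-cis and is kept for the C3 hydroxyl and the C4 methyl group.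

Key step: step 5

Convention: bicyclic compounds carry the numbering of the target (C3 angelate carbon; C4/C15 and C5/C14 the methyl-bearing carbons and their methyls; C7 isopropenyl carbon; C8 ketone; C9 second ester carbon; C10 ring-fusion CH; ring A = C1–C5 and C10; ring B = C5–C10); β is the face of C14, α the opposite face; "octal-9-ene" means the C9=C10 octalin. The SMILES of the Tebbe reagent is drawn in its open valence form Cp2Ti(Cl)–CH2–AlMe2, with the Cl→Al bridge left undrawn.

Assumption: the oxazaborolidinium ion from (S)-diphenylprolinol is taken to leave open the Si face at C7 of boron-bound methyl vinyl ketone (α-C–H···O binding model); should the adduct prove antipodal, the catalyst from (R)-diphenylprolinol is used with no other change.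

Step 1
Reactants: 1 2-methylcyclohexane-1,3-dione
Product: 2 2-methyl-3-oxocyclohex-1-en-1-yl trifluoromethanesulfonate
Conditions: Tf2O, pyridine, CH2Cl2, −78 → 0 °C
Reagents that add atoms: trifluoromethanesulfonic anhydride, O=S(=O)(OS(=O)(=O)C(F)(F)F)C(F)(F)F
Why: O-sulfonylation of the enol of a symmetric 1,3-dione gives the vinylogous triflate, and the symmetry removes any question of regiochemistry.

Step 2
Reactants: 2 2-methyl-3-oxocyclohex-1-en-1-yl trifluoromethanesulfonate; 3 (E)-2-(2-ethoxyethenyl)-4,4,5,5-tetramethyl-1,3,2-dioxaborolane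
Product: 4 3-[(E)-2-ethoxyethenyl]-2-methylcyclohex-2-en-1-one
Conditions: Pd(PPh3)4 (5 mol %), K3PO4, 1,4-dioxane/H2O, 80 °C
Reagents that add atoms: none
Why: Suzuki–Miyaura coupling of an electron-poor alkenyl triflate with an alkenyl boronate forms C9–C10 with retention of the E geometry.

Step 3
Reactants: 4 3-[(E)-2-ethoxyethenyl]-2-methylcyclohex-2-en-1-one
Product: 6 3-[(E)-2-(tert-butyldimethylsilyloxy)ethenyl]-2-methylcyclohex-2-en-1-one, via keto aldehyde 5 (not isolated)
Conditions: 1 M HCl, THF, 0 °C → rt; then (crude) TBSCl, Et3N, DMAP (cat.), CH2Cl2, 0 °C → rt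
Reagents that add atoms: water, O; tert-butyldimethylsilyl chloride, CC(C)(C)[Si](C)(C)Cl
Why: Acid hydrolysis of the vinylogous enol ether frees the aldehyde while the ring is still a robust enone; its doubly activated C9 methylene is then enolised by Et3N and silylated on the unhindered aldehyde oxygen (soft enolisation), and the push–pull dienone should settle in the E geometry.

Step 4
Reactants: 6 3-[(E)-2-(tert-butyldimethylsilyloxy)ethenyl]-2-methylcyclohex-2-en-1-one
Product: 7 1-[(E)-2-(tert-butyldimethylsilyloxy)ethenyl]-2-methyl-3-methylidenecyclohex-1-ene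
Conditions: Tebbe reagent Cp2Ti(μ-Cl)(μ-CH2)AlMe2, pyridine, THF/toluene, −40 → 0 °C; aq NaOH
Reagents that add atoms: Tebbe reagent Cp2Ti(μ-Cl)(μ-CH2)AlMe2, C[Al](C)C[Ti](Cl)(C1C=CC=C1)C1C=CC=C1
Why: Tebbe methylenation (titanium methylidene, oxatitanacyclobutane) converts even ester-like carbonyl groups under conditions that are neither basic nor protic, so the silyl enol ether survives and the acid-sensitive triene is formed last.

Step 5
Reactants: 7 1-[(E)-2-(tert-butyldimethylsilyloxy)ethenyl]-2-methyl-3-methylidenecyclohex-1-ene; 8 methyl vinyl ketone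
Product: 9 7α-acetyl-8α-(tert-butyldimethylsilyloxy)-5β-methyl-4-methylideneoctal-9-ene
Conditions: oxazaborolidinium catalyst [(S)-α,α-diphenylprolinol + tri-o-tolylboroxine; then HNTf2] (20 mol %), 8 (5 equiv), CH2Cl2, −78 → −20 °C; Et3N quench
Reagents that add atoms: none
Why: Boron-bound s-trans methyl vinyl ketone (lowered LUMO) and the 8-silyloxy diene (raised HOMO, largest coefficient at C5) combine in a concerted, asynchronous [4+2] cycloaddition in which C5–C6 bonding leads and C7–C8 follows; the closest known reaction type is the oxazaborolidinium-catalysed Diels–Alder reaction of 1-silyloxy dienes with vinyl ketones. Ring B closes as a six-membered ring by intermolecular [4+2] cycloaddition, both bonds forming suprafacially on diene and enone. C7 is set by the enone face left open by the catalyst, C8 by the E geometry of the enol ether together with the endo rule (silyloxy and acetyl cis), and C5 by the diene face that the endo, catalyst-bound enone engages (C14 trans to both). The step needs ortho regiochemistry, secured by the C8 silyloxy donor polarising the diene toward C5 and by the unsubstituted C6 meeting the crowded C5, and endo selectivity, secured by the bound carbonyl lying under C9–C10. It also needs periselectivity, which holds because the C4 methylene is locked s-trans to C5=C10 and cannot act as a diene.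

Step 6
Reactants: 9 7α-acetyl-8α-(tert-butyldimethylsilyloxy)-5β-methyl-4-methylideneoctal-9-ene
Product: 10 7α-acetyl-8α-(tert-butyldimethylsilyloxy)-5β-methyl-4-methylideneoctal-9-en-3α-ol
Conditions: SeO2 (0.5 equiv), t-BuOOH (3 equiv), CH2Cl2, 0 °C → rt
Reagents that add atoms: selenium dioxide, O=[Se]=O; tert-butyl hydroperoxide, CC(C)(C)OO
Why: Catalytic SeO2/t-BuOOH allylic hydroxylation (ene reaction, then [2,3]-sigmatropic shift) should attack the unhindered C4=C15 alkene, whose only allylic hydrogens are on C3, in preference to the shielded and inductively deactivated C9=C10 alkene, and should deliver oxygen to the α face of C3, anti to the axial C14 methyl that stands 1,3 to it.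

Step 7
Reactants: 10 7α-acetyl-8α-(tert-butyldimethylsilyloxy)-5β-methyl-4-methylideneoctal-9-en-3α-ol
Product: 11 7α-acetyl-8α-(tert-butyldimethylsilyloxy)-4β,5β-dimethyloctal-9-en-3α-ol
Conditions: [Ir(cod)(PCy3)(py)]PF6 (5 mol %), H2 (1 atm), CH2Cl2, 0 °C → rt
Reagents that add atoms: none
Why: Hydroxyl-directed homogeneous hydrogenation: iridium held by the 3α-hydroxyl adds H2 to the α face of the allylic C4=C15 bond, the face also left open by the C14 methyl, so C15 ends β (cis to C14, trans to the hydroxyl), while the hindered trisubstituted C9=C10 alkene should remain.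

Step 8
Reactants: 11 7α-acetyl-8α-(tert-butyldimethylsilyloxy)-4β,5β-dimethyloctal-9-en-3α-ol
Product: 12 8α-(tert-butyldimethylsilyloxy)-7α-isopropenyl-4β,5β-dimethyloctal-9-en-3α-ol
Conditions: Tebbe reagent Cp2Ti(μ-Cl)(μ-CH2)AlMe2 (3 equiv), pyridine, THF/toluene, −40 → 0 °C; aq NaOH
Reagents that add atoms: Tebbe reagent Cp2Ti(μ-Cl)(μ-CH2)AlMe2, C[Al](C)C[Ti](Cl)(C1C=CC=C1)C1C=CC=C1
Why: Tebbe methylenation turns the acetyl group into the isopropenyl group without enolisation, so C7 keeps its configuration and the β-silyloxy group is not eliminated; the free hydroxyl only consumes one equivalent as a titanium alkoxide that is hydrolysed on work-up.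

Step 9
Reactants: 12 8α-(tert-butyldimethylsilyloxy)-7α-isopropenyl-4β,5β-dimethyloctal-9-en-3α-ol
Product: 13 7α-isopropenyl-4β,5β-dimethyloctal-9-ene-3α,8α-diol
Conditions: Bu4NF, THF, 0 °C → rt
Reagents that add atoms: none
Why: Fluoride-induced cleavage of the silyl ether frees the allylic C8 alcohol; no base-sensitive carbonyl group is present at this stage.

Step 10
Reactants: 13 7α-isopropenyl-4β,5β-dimethyloctal-9-ene-3α,8α-diol
Product: 14 3α-hydroxy-7α-isopropenyl-4β,5β-dimethyloctal-9-en-8-one
Conditions: MnO2 (activated, excess), CH2Cl2, rt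
Reagents that add atoms: none
Why: MnO2 oxidises only the allylic C8 alcohol, leaving the saturated C3 alcohol, and its neutral surface should not move the isopropenyl double bond into conjugation.

Step 11
Reactants: 14 3α-hydroxy-7α-isopropenyl-4β,5β-dimethyloctal-9-en-8-one
Product: 15 7α-isopropenyl-4β,5β-dimethyl-3α-(triethylsilyloxy)octal-9-en-8-one
Conditions: Et3SiCl, imidazole, DMF, 0 °C
Reagents that add atoms: chlorotriethylsilane, CC[Si](CC)(CC)Cl
Why: Silylation of the secondary alcohol under weakly basic conditions masks the C3 oxygen for the dissolving-metal step with a group that comes off later under mild acid fluoride.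

Step 12
Reactants: 15 7α-isopropenyl-4β,5β-dimethyl-3α-(triethylsilyloxy)octal-9-en-8-one
Product: 17 7α-isopropenyl-4β,5β-dimethyl-3α-(triethylsilyloxy)-8-(trimethylsilyloxy)-10αH-octal-8-ene, via lithium enolate 16 (not isolated)
Conditions: Li (2.5 equiv), t-BuOH (1.0 equiv), NH3(l)/THF, −78 °C; isoprene; NH3 off; then Me3SiCl, Et3N, THF, 0 °C
Reagents that add atoms: chlorotrimethylsilane, C[Si](C)(C)Cl
Why: Dissolving-metal (Birch-type) enone reduction with reductive enolate trapping: the C10 carbanion is protonated axially on the α face, anti to the C14 methyl, giving the trans ring fusion, and the remaining enolate is regiospecifically C8–C9 and is silylated on oxygen; the isolated isopropenyl alkene and the silyl ether are inert.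

Step 13
Reactants: 17 7α-isopropenyl-4β,5β-dimethyl-3α-(triethylsilyloxy)-8-(trimethylsilyloxy)-10αH-octal-8-ene
Product: 19 9α-hydroxy-7α-isopropenyl-4β,5β-dimethyl-3α-(triethylsilyloxy)-10αH-decalin-8-one, via silyloxy epoxide 18 (not isolated)
Conditions: dimethyldioxirane (1.05 equiv), acetone/CH2Cl2, −78 °C; then citric acid, MeOH, 0 °C
Reagents that add atoms: dimethyldioxirane, CC1(C)OO1
Why: Rubottom oxidation: the electron-rich silyl enol ether is epoxidised much faster than the isopropenyl group, from the α face because the axial C14 methyl blocks the β approach to C9, and brief acid methanolysis of the silyloxy epoxide should give the equatorial 9α-hydroxy ketone and spare the triethylsilyl ether.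

Step 14
Reactants: 19 9α-hydroxy-7α-isopropenyl-4β,5β-dimethyl-3α-(triethylsilyloxy)-10αH-decalin-8-one; 20 (E)-3-methylpent-2-enoic acid
Product: 21 7α-isopropenyl-4β,5β-dimethyl-9α-[(E)-3-methylpent-2-enoyloxy]-3α-(triethylsilyloxy)-10αH-decalin-8-one
Conditions: DCC, DMAP (0.2 equiv), CH2Cl2, 0 °C → rt
Reagents that add atoms: none
Why: Steglich esterification of the only free hydroxyl; low temperature and little DMAP limit deconjugation of the β,β-disubstituted enoate and keep the β,γ-unsaturated ketone away from strong base.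

Step 15
Reactants: 21 7α-isopropenyl-4β,5β-dimethyl-9α-[(E)-3-methylpent-2-enoyloxy]-3α-(triethylsilyloxy)-10αH-decalin-8-one
Product: 22 3α-hydroxy-7α-isopropenyl-4β,5β-dimethyl-9α-[(E)-3-methylpent-2-enoyloxy]-10αH-decalin-8-one
Conditions: HF·pyridine, pyridine, THF, 0 °C → rt
Reagents that add atoms: none
Why: Buffered HF cleaves the triethylsilyl ether under mildly acidic conditions that leave the α-acyloxy ketone, the enoate and the isopropenyl group untouched.

Step 16
Reactants: 22 3α-hydroxy-7α-isopropenyl-4β,5β-dimethyl-9α-[(E)-3-methylpent-2-enoyloxy]-10αH-decalin-8-one; 23 angelic acid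
Product: 25 CNP0301161.1 [(3R,4R,5R,7S,9S,10R)-3-angeloyloxy-7-isopropenyl-4,5-dimethyl-9-[(E)-3-methylpent-2-enoyloxy]decalin-8-one], via angelic 2,4,6-trichlorobenzoic anhydride 24 (not isolated)
Conditions: 23, 2,4,6-trichlorobenzoyl chloride, Et3N, toluene, rt; then 22, toluene, 75 °C
Reagents that add atoms: none
Why: Yamaguchi esterification through the mixed anhydride, run without a nucleophilic amine catalyst, is the standard way to attach an angelate without Z-to-E isomerisation to the tiglate, and the C3 hydroxyl is the only one left.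

Compound list
1 | 2-methylcyclohexane-1,3-dione | CC1C(=O)CCCC1=O | starting material
2 | 2-methyl-3-oxocyclohex-1-en-1-yl trifluoromethanesulfonate | CC1=C(OS(=O)(=O)C(F)(F)F)CCCC1=O | intermediate
3 | (E)-2-(2-ethoxyethenyl)-4,4,5,5-tetramethyl-1,3,2-dioxaborolane | CCO/C=C/B1OC(C)(C)C(C)(C)O1 | starting material
4 | 3-[(E)-2-ethoxyethenyl]-2-methylcyclohex-2-en-1-one | CCO/C=C/C1=C(C)C(=O)CCC1 | intermediate
5 | 2-(2-methyl-3-oxocyclohex-1-en-1-yl)acetaldehyde (keto aldehyde, not isolated) | CC1=C(CC=O)CCCC1=O | intermediate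
6 | 3-[(E)-2-(tert-butyldimethylsilyloxy)ethenyl]-2-methylcyclohex-2-en-1-one | CC1=C(/C=C/O[Si](C)(C)C(C)(C)C)CCCC1=O | intermediate
7 | 1-[(E)-2-(tert-butyldimethylsilyloxy)ethenyl]-2-methyl-3-methylidenecyclohex-1-ene | C=C1CCCC(/C=C/O[Si](C)(C)C(C)(C)C)=C1C | intermediate
8 | methyl vinyl ketone (but-3-en-2-one) | CC(=O)C=C | starting material
9 | (5R,7R,8S)-7-acetyl-8-(tert-butyldimethylsilyloxy)-5-methyl-4-methylideneoctal-9-ene (7α-acetyl, 8α-silyloxy, 5β-methyl) | CC(=O)[C@@H]1C[C@]2(C)C(=C)CCCC2=C[C@@H]1O[Si](C)(C)C(C)(C)C | intermediate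
10 | 7α-acetyl-8α-(tert-butyldimethylsilyloxy)-5β-methyl-4-methylideneoctal-9-en-3α-ol | CC(=O)[C@@H]1C[C@]2(C)C(=C)[C@H](O)CCC2=C[C@@H]1O[Si](C)(C)C(C)(C)C | intermediate
11 | 7α-acetyl-8α-(tert-butyldimethylsilyloxy)-4β,5β-dimethyloctal-9-en-3α-ol | CC(=O)[C@@H]1C[C@]2(C)[C@@H](C)[C@H](O)CCC2=C[C@@H]1O[Si](C)(C)C(C)(C)C | intermediate
12 | 8α-(tert-butyldimethylsilyloxy)-7α-isopropenyl-4β,5β-dimethyloctal-9-en-3α-ol | C=C(C)[C@@H]1C[C@]2(C)[C@@H](C)[C@H](O)CCC2=C[C@@H]1O[Si](C)(C)C(C)(C)C | intermediate
13 | 7α-isopropenyl-4β,5β-dimethyloctal-9-ene-3α,8α-diol | C=C(C)[C@@H]1C[C@]2(C)[C@@H](C)[C@H](O)CCC2=C[C@@H]1O | intermediate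
14 | 3α-hydroxy-7α-isopropenyl-4β,5β-dimethyloctal-9-en-8-one | C=C(C)[C@@H]1C[C@]2(C)[C@@H](C)[C@H](O)CCC2=CC1=O | intermediate
15 | 7α-isopropenyl-4β,5β-dimethyl-3α-(triethylsilyloxy)octal-9-en-8-one | C=C(C)[C@@H]1C[C@]2(C)[C@@H](C)[C@H](O[Si](CC)(CC)CC)CCC2=CC1=O | intermediate
16 | lithium 7α-isopropenyl-4β,5β-dimethyl-3α-(triethylsilyloxy)-10αH-octal-8-en-8-olate (lithium enolate, not isolated) | C=C(C)[C@@H]1C[C@]2(C)[C@@H](C)[C@H](O[Si](CC)(CC)CC)CC[C@H]2C=C1O[Li] | intermediate
17 | 7α-isopropenyl-4β,5β-dimethyl-3α-(triethylsilyloxy)-8-(trimethylsilyloxy)-10αH-octal-8-ene | C=C(C)[C@@H]1C[C@]2(C)[C@@H](C)[C@H](O[Si](CC)(CC)CC)CC[C@H]2C=C1O[Si](C)(C)C | intermediate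
18 | 8α,9α-epoxy-7α-isopropenyl-4β,5β-dimethyl-3α-(triethylsilyloxy)-8β-(trimethylsilyloxy)-10αH-decalin (silyloxy epoxide, not isolated) | C=C(C)[C@@H]1C[C@]2(C)[C@@H](C)[C@H](O[Si](CC)(CC)CC)CC[C@H]2[C@@H]3O[C@]13O[Si](C)(C)C | intermediate
19 | 9α-hydroxy-7α-isopropenyl-4β,5β-dimethyl-3α-(triethylsilyloxy)-10αH-decalin-8-one | C=C(C)[C@@H]1C[C@]2(C)[C@@H](C)[C@H](O[Si](CC)(CC)CC)CC[C@H]2[C@H](O)C1=O | intermediate
20 | (E)-3-methylpent-2-enoic acid | OC(=O)/C=C(\C)CC | starting material
21 | 7α-isopropenyl-4β,5β-dimethyl-9α-[(E)-3-methylpent-2-enoyloxy]-3α-(triethylsilyloxy)-10αH-decalin-8-one | C=C(C)[C@@H]1C[C@]2(C)[C@@H](C)[C@H](O[Si](CC)(CC)CC)CC[C@H]2[C@H](OC(=O)/C=C(\C)CC)C1=O | intermediate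
22 | 3α-hydroxy-7α-isopropenyl-4β,5β-dimethyl-9α-[(E)-3-methylpent-2-enoyloxy]-10αH-decalin-8-one | C=C(C)[C@@H]1C[C@]2(C)[C@@H](C)[C@H](O)CC[C@H]2[C@H](OC(=O)/C=C(\C)CC)C1=O | intermediate
23 | angelic acid, (Z)-2-methylbut-2-enoic acid | OC(=O)/C(C)=C\C | starting material
24 | angelic 2,4,6-trichlorobenzoic anhydride (not isolated) | C/C=C(/C)C(=O)OC(=O)c1c(Cl)cc(Cl)cc1Cl | intermediate
25 | CNP0301161.1, (3R,4R,5R,7S,9S,10R)-3-angeloyloxy-7-isopropenyl-4,5-dimethyl-9-[(E)-3-methylpent-2-enoyloxy]decalin-8-one (3α-ester, 4β,5β-dimethyl, 7α-isopropenyl, 9α-ester, 10αH) | C=C(C)[C@@H]1C[C@]2(C)[C@@H](C)[C@H](OC(=O)/C(C)=C\C)CC[C@H]2[C@H](OC(=O)/C=C(\C)CC)C1=O | target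

Total step count: 16 steps.
Longest linear sequence: 16 steps (1 → 25); 3, 8, 20 and 23 enter as purchased building blocks.

Steps most likely to fail

Step 5. The fully substituted C5 terminus carries the inward-pointing C14 methyl and may react too slowly. Acid-promoted loss of the silyl group, or open-chain conjugate addition of the trienyl ether without ring closure, could then overtake cycloaddition, and the sense of enantioinduction could be opposite to the assumed one. The fallback replaces catalyst control by auxiliary control with a more electrophilic, two-point-bound dienophile. It sets out from 7: cycloaddition with (S)-3-acryloyl-4-benzyloxazolidin-2-one under Et2AlCl in CH2Cl2 at −78 °C should give the imide adduct F1, in which the oxazolidinone shields the Re face at C7. Transamination with MeNHOMe·HCl/Me3Al should give the N-methoxy-N-methylamide F2, and MeMgBr in THF at 0 °C brings the sequence back to the route at 9.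

Step 6. Oxygen may be delivered to the β face of C3 (syn to C14) in the sigmatropic shift, or the ene step may compete at the C9=C10 alkene. The fallback corrects C3 by inversion instead of relying on the direct facial preference. It sets out from 9: the same oxidation is run and the alcohol obtained, the 3β-epimer F3, is separated and inverted under Mitsunobu conditions (PPh3, diisopropyl azodicarboxylate, 4-nitrobenzoic acid, toluene, 0 °C) to the 3α 4-nitrobenzoate F4. Methanolysis with K2CO3 in MeOH at 0 °C comes back to the route at 10.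

Step 4. Methylenation of the electron-rich, ester-like carbonyl of 6 may stall, with loss of the silyl group or isomerisation of the triene on work-up. The fallback reverses the order, so the olefination is done on the robust ethyl ether. It sets out from 4: Wittig methylenation (Ph3P=CH2, THF, 0 °C → rt) should give the ethoxy triene F5. Brief hydrolysis on oxalic acid-wetted silica in CH2Cl2 at 0 °C should give 2-(2-methyl-3-methylidenecyclohex-1-en-1-yl)acetaldehyde F6. Soft enolisation with TBSOTf and Et3N in CH2Cl2 at −78 °C then returns to the route at 7; any Z enol ether formed is expected to be inert in step 5.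

Further compounds
F1 | step 5 | (S)-4-benzyl-3-{[8α-(tert-butyldimethylsilyloxy)-5β-methyl-4-methylideneoctal-9-en-7α-yl]carbonyl}oxazolidin-2-one (imide adduct) | O=C1OC[C@H](Cc2ccccc2)N1C(=O)[C@@H]1C[C@]2(C)C(=C)CCCC2=C[C@@H]1O[Si](C)(C)C(C)(C)C
F2 | step 5 | 8α-(tert-butyldimethylsilyloxy)-N-methoxy-N,5β-dimethyl-4-methylideneoctal-9-ene-7α-carboxamide | CON(C)C(=O)[C@@H]1C[C@]2(C)C(=C)CCCC2=C[C@@H]1O[Si](C)(C)C(C)(C)C
F3 | step 6 | 7α-acetyl-8α-(tert-butyldimethylsilyloxy)-5β-methyl-4-methylideneoctal-9-en-3β-ol | CC(=O)[C@@H]1C[C@]2(C)C(=C)[C@@H](O)CCC2=C[C@@H]1O[Si](C)(C)C(C)(C)C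
F4 | step 6 | 7α-acetyl-8α-(tert-butyldimethylsilyloxy)-5β-methyl-4-methylideneoctal-9-en-3α-yl 4-nitrobenzoate | CC(=O)[C@@H]1C[C@]2(C)C(=C)[C@H](OC(=O)c3ccc(cc3)[N+](=O)[O-])CCC2=C[C@@H]1O[Si](C)(C)C(C)(C)C
F5 | step 4 | 1-[(E)-2-ethoxyethenyl]-2-methyl-3-methylidenecyclohex-1-ene | CCO/C=C/C1=C(C)C(=C)CCC1
F6 | step 4 | 2-(2-methyl-3-methylidenecyclohex-1-en-1-yl)acetaldehyde | CC1=C(CC=O)CCCC1=C
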